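Slowness is the question in this flask: Thursday's table follows Q and Z.Q but not E, so how slowly E reacts with Z has to be reckoned through the fraction left, not the fraction made.

- Thursday's: Q 0.030 M; E 0.030 M; Z 4 equiv; G 5 mol%; run made earlier
- flask: Q 0.020 M; Z 4.00 equiv; G 5 mol%; E 0.020 M; time 10 h

- Thursday's (time / h: Q / %, Z.Q / %): 0.417: 9.7, 41.1; 0.833: 2.8, 49.2; 1.33: 0.9, 50.3; 1.50: 0.1, 51.1; 2.00: 0.3, 51.3; 2.50: 0, 50.4; 3.00: 0, 50.6

(standard deviation of a reading: 0.5 percentage points)

- Z is single-handed; Q and E are mirror images of each other, charged as a racemate, each of them at the stated concentration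
- the numbers in the tables scatter with a standard deviation of 0.5 percentage points
- no earlier run changes the charge of G; that part of a forecast is a guess
- the handed part of Z does not stay in what it makes, so the products of the two hands are mirror images too

- share of the Q and E together used up at 10 h
- Z.Q at 10 h, in percent of the Q and E together charged
- E at 10 h, in percent of the Q and E together charged

In Thursday's run Q, half of the charge, stood at 9.7% after 0.417 h. Dividing the logarithm of that fraction left by the time and by the starting [Z] of 0.120 M gives a reading of the second-order constant of Q with Z, kQ = 32.8 L mol⁻¹ h⁻¹. For the new flask we reckon [Z] as 0.0600 M, its charge less the Q it takes, and with [Z] held at that value we take the exposure X = kQ[Z]t over 10 h as 19.7. If s is the selectivity factor, the constant of Q over that of E, then we reckon that E keeps exp(-X/s) of its charge.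

From above, in this reckoning, an E that does not react stays at its charge, half of what was charged. From below, s of one gives <0.001% by the same reckoning, too low to be of use. Thursday's table has no column for E, so we narrow the bracket by an estimate, with the forecast's own “Guessing selectivity around 50–100”, and its two ends give us E between 33.7% and 41.1%. The forecast says E 46%, within 32% to 50%, with conversion 54% and Z.Q 50.6%, so its central E stands above our bracket.

The flask gives E 34.5%, inside our bracket and below the forecast, with conversion 65.5% and Z.Q 50.4%.

    Z + E → Z.E (k = 1.76 × 10⁻⁴ L mol⁻¹ s⁻¹)
    Q + G ⇌ E + G, rate k2*[G]*[Q] forward; the back reaction follows from the equilibrium constant (k = 0.191 L mol⁻¹ s⁻¹)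
    Z + G → Z.G (k = 4.97 × 10⁻⁴ L mol⁻¹ s⁻¹)
    G → J (k = 0.00392 s⁻¹)
    Z + Q → Z.Q (k = 0.0109 L mol⁻¹ s⁻¹)

At the start of the flask Z is used by Q 62 times as fast as by E. In the neighbouring flask with 1.00 equiv of Z, [Z] and [Q] start equal, so we reckon the fraction of Q left as one over one plus kQ[Z]t with the starting [Z], which is 13.2%, and that neighbour holds 13% of its charged Q at 10.0 h.

Readings and results stem from a simulated flask with constants of no real substance; scatter was added.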